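**Retrosynthetic overview**
1. C8–O ester: 21 ⇒ hydroxy-ketone 18 + CO + but-2-yn-1-yl acetate 20 (Pd-catalysed hydroalkoxycarbonylation, which also builds the (E)-enoate).
2. Ten-membered ring (formed last): 18 ⇒ bicyclic 1,4-diene lactone 15 by ozonolytic scission of the ring-fusion C=C into two C=O; the ring cis-olefin becomes the (Z)-C1=C10 alkene; the C8 carbonyl is then reduced.
3. 15 ⇒ aromatic trans-lactone ester 10 (saponification/Birch reduction, then decarboxylative methylenation).
4. γ-Lactone (second ring): 10 ⇒ benzylic epoxide 8 + dimethyl malonate; 8 ⇒ dihydronaphthalene 7 by Jacobsen epoxidation (sets C6 and, by inversion, C7).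
5. Carbocycle A (first ring closed; the arene is bought): 7 ⇒ tetralone 5 ⇒ acid 4 (Ir asymmetric hydrogenation sets C4) ⇒ 4′-methylacetophenone 1 + phosphonium salt 2.

Assumption: germacrane locants are used in the explanations (C1=C10 ring olefin, C3 ketone, C4 methyl-bearing carbon, C6 lactone O, C7, C8 ester O, C11–C13 methylene-lactone carbons), and the Ir catalyst enantiomer in step 2 is the one that gives (R)-4 (its antipode is used if it gives S).

Step 1
Reactants: 1 4′-methylacetophenone; 2 (2-carboxyethyl)triphenylphosphonium bromide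
Product: 3 (3E)-4-(4-methylphenyl)pent-3-enoic acid
Conditions: NaHMDS (2.5 equiv), THF, −20 °C → rt; aq. HCl; recrystallise
Reagents that add atoms: none
Why: Wittig olefination with the carboxylate-bearing non-stabilised ylide turns the aryl methyl ketone into the β,γ-unsaturated acid, the E isomer (aryl trans to CH2CO2H) predominating and being purified by crystallisation; no stereocentre is formed.

Step 2
Reactants: 3 (3E)-4-(4-methylphenyl)pent-3-enoic acid
Product: 4 (4R)-4-(4-methylphenyl)pentanoic acid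
Conditions: [Ir(cod)(SIPHOX)]BArF (0.5 mol%), H2 (6 atm), Cs2CO3 (0.5 equiv), MeOH, rt
Reagents that add atoms: none
Why: Carboxylate-directed Ir-catalysed asymmetric hydrogenation of a β,γ-unsaturated acid (spiro phosphine–oxazoline type) adds H2 to one enantioface of the trisubstituted styrenic olefin and sets the benzylic methyl stereocentre (C4, R) under catalyst control.

Step 3
Reactants: 4 (4R)-4-(4-methylphenyl)pentanoic acid
Product: 5 (4R)-4,7-dimethyl-3,4-dihydronaphthalen-1(2H)-one
Conditions: Eaton's reagent (P2O5/MsOH), 25–40 °C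
Reagents that add atoms: none
Why: Intramolecular Friedel–Crafts acylation closes the six-membered ketone ring ortho to the side chain (both ortho positions are equivalent); the benzylic stereocentre is not involved.

Step 4
Reactants: 5 (4R)-4,7-dimethyl-3,4-dihydronaphthalen-1(2H)-one
Product: 7 (1R)-1,6-dimethyl-1,2-dihydronaphthalene, via tetralol 6 (not isolated)
Conditions: NaBH4, MeOH, 0 °C; then p-TsOH·H2O (2 mol%), PhMe, 80 °C
Reagents that add atoms: none
Why: Borohydride reduction of the aryl ketone followed by acid-catalysed E1 dehydration of the benzylic alcohol gives the conjugated cis-styrenic olefin from both carbinol epimers; C4 is untouched.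

Step 5
Reactants: 7 (1R)-1,6-dimethyl-1,2-dihydronaphthalene
Product: 8 (1aR,3R,7bS)-3,6-dimethyl-1a,2,3,7b-tetrahydronaphtho[1,2-b]oxirene
Conditions: (S,S)-Jacobsen Mn(salen)Cl (3 mol%), 4-phenylpyridine N-oxide (20 mol%), aq. NaOCl (pH 11.3), CH2Cl2, 0 °C
Reagents that add atoms: sodium hypochlorite, [Na+].[O-]Cl
Why: Jacobsen–Katsuki epoxidation of a cyclic cis-styrenic olefin; the (S,S)-catalyst gives the benzylic-S, homobenzylic-R epoxide (as with indene and 1,2-dihydronaphthalene), which is also the face anti to the pseudo-axial C4 methyl (matched case), so the C6–O stereocentre is set by the catalyst.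

Step 6
Reactants: 8 (1aR,3R,7bS)-3,6-dimethyl-1a,2,3,7b-tetrahydronaphtho[1,2-b]oxirene; 9 dimethyl malonate
Product: 10 methyl (3aR,5R,9bR)-5,8-dimethyl-2-oxo-1,2,3a,4,5,9b-hexahydronaphtho[2,1-b]furan-1-carboxylate
Conditions: NaOMe (1.2 equiv), MeOH/THF, 65 °C; AcOH quench
Reagents that add atoms: none
Why: Malonate opens the epoxide by SN2 attack at the benzylic carbon with inversion (trans-diaxial, Fürst–Plattner; attack at the other carbon would put the nucleophile syn-diaxial to the C4 methyl), which sets C7, and the freed alkoxide lactonises onto one ester to give the trans-fused γ-lactone (classical malonate–epoxide lactone synthesis); the α-carbon is an inconsequential epimer mixture.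

Step 7
Reactants: 10 methyl (3aR,5R,9bR)-5,8-dimethyl-2-oxo-1,2,3a,4,5,9b-hexahydronaphtho[2,1-b]furan-1-carboxylate
Product: 13 (3aR,5R,9bR)-5,8-dimethyl-2-oxo-1,2,3a,4,5,6,9,9b-octahydronaphtho[2,1-b]furan-1-carboxylic acid, via hydroxy-malonate dilithium salt 11 (not isolated), via hexahydro dilithium salt 12 (not isolated)
Conditions: LiOH, THF/H2O, rt; evaporate; Li, NH3(l), THF, t-BuOH, −78 → −33 °C; NH4Cl; aq. HCl (pH 2), 0 °C → rt
Reagents that add atoms: lithium hydroxide, [Li+].[OH-]
Why: Saponification turns both carbonyl groups into carboxylates that survive dissolving metal; Birch reduction of the trialkylbenzene then leaves the alkyl-bearing carbons sp2 (ring-fusion tetrasubstituted and methyl-bearing trisubstituted olefins of a 1,4-diene), and acidification relactonises the trans γ-hydroxy acid without touching a stereocentre.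

Step 8
Reactants: 13 (3aR,5R,9bR)-5,8-dimethyl-2-oxo-1,2,3a,4,5,6,9,9b-octahydronaphtho[2,1-b]furan-1-carboxylic acid
Product: 15 (3aR,5R,9bS)-5,8-dimethyl-1-methylidene-3a,4,5,6,9,9b-hexahydronaphtho[2,1-b]furan-2(1H)-one, via Mannich base 14 (not isolated)
Conditions: 37% aq. HCHO, Et2NH, THF, 0 °C → rt; then NaOAc, AcOH, 70 °C
Reagents that add atoms: formaldehyde, C=O
Why: Decarboxylative Mannich methylenation (Knoevenagel–Doebner type): the malonic half-acid condenses with formaldehyde/diethylamine and the Mannich base loses CO2 and amine on warming to give the α-methylene lactone; existing stereocentres are not touched.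

Step 9
Reactants: 15 (3aR,5R,9bS)-5,8-dimethyl-1-methylidene-3a,4,5,6,9,9b-hexahydronaphtho[2,1-b]furan-2(1H)-one
Product: 18 (3aR,4R,6Z,10R,11aR)-4-hydroxy-6,10-dimethyl-3-methylidene-3a,4,5,8,10,11-hexahydrocyclodeca[b]furan-2,9(3H,11aH)-dione, via ozonide 16 (not isolated), via macrocyclic dione 17 (not isolated)
Conditions: O3 (1.0 equiv, Sudan Red end point), CH2Cl2, −78 °C; PPh3, −78 → 0 °C; then MeOH, CeCl3·7H2O, NaBH4 (0.5 equiv), −78 °C; AcOH
Reagents that add atoms: ozone, [O-][O+]=O
Why: Ozonolysis: electrophilic ozone attacks the most electron-rich, tetrasubstituted ring-fusion olefin, and phosphine reduction of the ozonide opens the bicycle to the ten-membered 1,6-dione whose ring-derived cis olefin is the required Z-alkene; in the Luche reduction the more electrophilic C8 ketone (β-acyloxy, next to the lactone) reacts first, its alkoxide masks C3=O as the transannular hemiketal, and hydride enters from the peripheral face anti to the C6–C7 ring bond (Felkin–Anh, 1,3-anti to the C6 oxygen) to give the 8R carbinol.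

Step 10
Reactants: 19 but-2-yn-1-ol
Product: 20 but-2-yn-1-yl acetate
Conditions: Ac2O, Et3N, DMAP (cat.), CH2Cl2, 0 °C → rt
Reagents that add atoms: acetic anhydride, CC(=O)OC(C)=O
Why: Standard DMAP-catalysed O-acetylation of a primary propargylic alcohol.

Step 11
Reactants: 18 (3aR,4R,6Z,10R,11aR)-4-hydroxy-6,10-dimethyl-3-methylidene-3a,4,5,8,10,11-hexahydrocyclodeca[b]furan-2,9(3H,11aH)-dione; 20 but-2-yn-1-yl acetate
Product: 21 (3aS,4R,6Z,10R,11aR)-6,10-dimethyl-3-methylidene-2,9-dioxo-2,3,3a,4,5,8,9,10,11,11a-decahydrocyclodeca[b]furan-4-yl (2E)-2-[(acetyloxy)methyl]but-2-enoate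
Conditions: Pd(OAc)2 (5 mol%), 2-pyridyldiphenylphosphine (20 mol%), TsOH·H2O (10 mol%), CO (20 bar), 20 (3 equiv), CH2Cl2/PhMe, 40 °C
Reagents that add atoms: carbon monoxide, [C-]#[O+]
Why: Proposed new method: Pd–H adds syn across the alkyne of 20 with Pd on the carbon next to CH2OAc (inductive bias and acetate-carbonyl chelation, the regiochemistry seen in Pd hydrometalation of propargylic esters), CO inserts, and the acyl–Pd is captured by the C8 hydroxyl of the open hydroxy-ketone tautomer of 18, so the ester C–O bond and the whole (E)-2-(acetoxymethyl)but-2-enoate unit form in one step with retention at C8 (syn H/CO2R addition fixes E) while the alkyne reacts far faster than the α-methylene lactone or the ring olefin; the closest known reaction type is the Drent/Beller Pd-catalysed hydroalkoxycarbonylation of alkynes with simple alcohols (2-butyne to tiglates), not yet shown with a propargylic ester and a hindered polyfunctional secondary alcohol as the limiting partner.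

**Compound list**
1 | 4′-methylacetophenone | CC(=O)c1ccc(C)cc1 | starting material
2 | (2-carboxyethyl)triphenylphosphonium bromide | OC(=O)CC[P+](c1ccccc1)(c1ccccc1)c1ccccc1.[Br-] | starting material
3 | (3E)-4-(4-methylphenyl)pent-3-enoic acid | C/C(=C\CC(O)=O)c1ccc(C)cc1 | intermediate
4 | (4R)-4-(4-methylphenyl)pentanoic acid | C[C@H](CCC(O)=O)c1ccc(C)cc1 | intermediate
5 | (4R)-4,7-dimethyl-3,4-dihydronaphthalen-1(2H)-one | O=C1CC[C@@H](C)c2ccc(C)cc12 | intermediate
6 | (4R)-4,7-dimethyl-1,2,3,4-tetrahydronaphthalen-1-ol (both C1 epimers) | OC1CC[C@@H](C)c2ccc(C)cc12 | intermediate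
7 | (1R)-1,6-dimethyl-1,2-dihydronaphthalene | C[C@@H]1CC=Cc2cc(C)ccc12 | intermediate
8 | (1aR,3R,7bS)-3,6-dimethyl-1a,2,3,7b-tetrahydronaphtho[1,2-b]oxirene | O1[C@@H]2C[C@@H](C)c3ccc(C)cc3[C@H]12 | intermediate
9 | dimethyl malonate | COC(=O)CC(=O)OC | starting material
10 | methyl (3aR,5R,9bR)-5,8-dimethyl-2-oxo-1,2,3a,4,5,9b-hexahydronaphtho[2,1-b]furan-1-carboxylate (trans-fused; C1 epimers) | COC(=O)C1C(=O)O[C@@H]2C[C@@H](C)c3ccc(C)cc3[C@@H]12 | intermediate
11 | dilithium 2-[(1R,2R,4R)-2-hydroxy-4,7-dimethyl-1,2,3,4-tetrahydronaphthalen-1-yl]propanedioate | [Li+].[Li+].[O-]C(=O)C(C([O-])=O)[C@@H]1c2cc(C)ccc2[C@H](C)C[C@H]1O | intermediate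
12 | dilithium 2-[(1R,2R,4R)-2-hydroxy-4,7-dimethyl-1,2,3,4,5,8-hexahydronaphthalen-1-yl]propanedioate | [Li+].[Li+].[O-]C(=O)C(C([O-])=O)[C@@H]1C2=C(CC=C(C)C2)[C@H](C)C[C@H]1O | intermediate
13 | (3aR,5R,9bR)-5,8-dimethyl-2-oxo-1,2,3a,4,5,6,9,9b-octahydronaphtho[2,1-b]furan-1-carboxylic acid (C1 epimers) | OC(=O)C1C(=O)O[C@@H]2C[C@@H](C)C3=C(CC(C)=CC3)[C@@H]12 | intermediate
14 | (3aR,5R,9bS)-1-[(diethylamino)methyl]-5,8-dimethyl-2-oxo-1,2,3a,4,5,6,9,9b-octahydronaphtho[2,1-b]furan-1-carboxylic acid (Mannich base; C1 epimers) | CCN(CC)CC1(C(O)=O)C(=O)O[C@@H]2C[C@@H](C)C3=C(CC(C)=CC3)[C@@H]12 | intermediate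
15 | (3aR,5R,9bS)-5,8-dimethyl-1-methylidene-3a,4,5,6,9,9b-hexahydronaphtho[2,1-b]furan-2(1H)-one | C=C1C(=O)O[C@@H]2C[C@@H](C)C3=C(CC(C)=CC3)[C@@H]12 | intermediate
16 | ozonide of 15: 1,2,4-trioxolane bridging the former ring-fusion carbons C5a and C9a (bridgehead configuration a mixture, lost in the same flask) | C=C1C(=O)O[C@@H]2C[C@@H](C)C34OOC(O3)(CC(C)=CC4)[C@@H]12 | intermediate
17 | (3aS,6Z,10R,11aR)-6,10-dimethyl-3-methylidene-3a,5,8,10,11,11a-hexahydrocyclodeca[b]furan-2,4,9(3H)-trione | C=C1C(=O)O[C@@H]2C[C@@H](C)C(=O)C/C=C(/C)CC(=O)[C@@H]12 | intermediate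
18 | (3aR,4R,6Z,10R,11aR)-4-hydroxy-6,10-dimethyl-3-methylidene-3a,4,5,8,10,11-hexahydrocyclodeca[b]furan-2,9(3H,11aH)-dione (in equilibrium with its 4,9-transannular hemiketal) | C=C1C(=O)O[C@@H]2C[C@@H](C)C(=O)C/C=C(/C)C[C@@H](O)[C@@H]12 | intermediate
19 | but-2-yn-1-ol | CC#CCO | starting material
20 | but-2-yn-1-yl acetate | CC#CCOC(C)=O | intermediate
21 | (3aS,4R,6Z,10R,11aR)-6,10-dimethyl-3-methylidene-2,9-dioxo-2,3,3a,4,5,8,9,10,11,11a-decahydrocyclodeca[b]furan-4-yl (2E)-2-[(acetyloxy)methyl]but-2-enoate | C=C1C(=O)O[C@@H]2C[C@@H](C)C(=O)C/C=C(/C)C[C@@H](OC(=O)/C(=C/C)COC(C)=O)[C@@H]12 | target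

**Step count and risk**
Total steps: 11. Longest linear sequence: 10 (steps 1–9, then 11).

The three steps most likely to fail are 7, 9 and 11.

Step 7 (Birch reduction of a polar dilithium salt; possible decarboxylation or incomplete relactonisation on work-up). The fallback sets out from 10 and comes back at 15. Krapcho demethoxycarbonylation (NaCl, wet DMSO, 150 °C) gives the plain trans-lactone (3aR,5R,9bR)-5,8-dimethyl-3a,4,5,9b-tetrahydronaphtho[2,1-b]furan-2(1H)-one F1. LiAlH4 (THF, 0 °C) opens it to the diol (1R,2R,4R)-1-(2-hydroxyethyl)-4,7-dimethyl-1,2,3,4-tetrahydronaphthalen-2-ol F2. A standard Birch reduction of this neutral substrate (Li, NH3, THF, t-BuOH) gives the diene diol (1R,2R,4R)-1-(2-hydroxyethyl)-4,7-dimethyl-1,2,3,4,5,8-hexahydronaphthalen-2-ol F3. TEMPO/PhI(OAc)2 oxidative lactonisation rebuilds the γ-lactone as (3aR,5R,9bR)-5,8-dimethyl-3a,4,5,6,9,9b-hexahydronaphtho[2,1-b]furan-2(1H)-one F4. LDA then Eschenmoser's salt gives the α-aminomethyl lactone (3aR,5R,9bR)-1-[(dimethylamino)methyl]-5,8-dimethyl-3a,4,5,6,9,9b-hexahydronaphtho[2,1-b]furan-2(1H)-one F5, and MeI followed by NaHCO3 eliminates to 15.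

Step 9 (ozone may not discriminate well enough between the tetrasubstituted and the trisubstituted olefin; the dione is prone to transannular aldol; site and face selectivity of the reduction rest on the models given). The fallback sets out from 15 and comes back at 18. mCPBA (1.0 equiv, NaHCO3, CH2Cl2, −20 °C), which separates tetra- from trisubstituted olefins better than ozone, gives the ring-fusion 5a,9a-epoxide of 15 F6. Aqueous HClO4 in THF opens it to the ring-fusion 5a,9a-trans-diol F7. Pb(OAc)4 glycol cleavage (Criegee oxidation, which unlike periodate also cleaves trans-diaxial ditertiary diols) then gives the dione 17, this time isolated, and the same Luche reduction leads to 18.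

Step 11 (the proposed new step: regiochemistry of hydropalladation, slow capture of the acyl–Pd by a hindered, hemiketal-masked alcohol, acid sensitivity of the β,γ-enone). The fallback uses known chemistry, sets out from 18 and comes back at 21. Morita–Baylis–Hillman reaction of tert-butyl acrylate with acetaldehyde (DABCO) gives tert-butyl 3-hydroxy-2-methylidenebutanoate F8. Ac2O/DMAP gives tert-butyl 3-(acetyloxy)-2-methylidenebutanoate F9. Catalytic DABCO in refluxing THF effects the SN2′/SN2′ 1,3-acetoxy shift to the thermodynamic tert-butyl (2E)-2-[(acetyloxy)methyl]but-2-enoate F10. TFA in CH2Cl2 frees (2E)-2-[(acetyloxy)methyl]but-2-enoic acid F11. Yamaguchi activation (2,4,6-trichlorobenzoyl chloride, Et3N) gives (2E)-2-[(acetyloxy)methyl]but-2-enoic 2,4,6-trichlorobenzoic anhydride F12, which acylates 18 in the presence of DMAP to give 21.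

**Further compounds**
F1 | step 7 | (3aR,5R,9bR)-5,8-dimethyl-3a,4,5,9b-tetrahydronaphtho[2,1-b]furan-2(1H)-one | C1C(=O)O[C@@H]2C[C@@H](C)c3ccc(C)cc3[C@@H]12
F2 | step 7 | (1R,2R,4R)-1-(2-hydroxyethyl)-4,7-dimethyl-1,2,3,4-tetrahydronaphthalen-2-ol | OCC[C@@H]1c2cc(C)ccc2[C@H](C)C[C@H]1O
F3 | step 7 | (1R,2R,4R)-1-(2-hydroxyethyl)-4,7-dimethyl-1,2,3,4,5,8-hexahydronaphthalen-2-ol | OCC[C@@H]1C2=C(CC=C(C)C2)[C@H](C)C[C@H]1O
F4 | step 7 | (3aR,5R,9bR)-5,8-dimethyl-3a,4,5,6,9,9b-hexahydronaphtho[2,1-b]furan-2(1H)-one | C1C(=O)O[C@@H]2C[C@@H](C)C3=C(CC(C)=CC3)[C@@H]12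
F5 | step 7 | (3aR,5R,9bR)-1-[(dimethylamino)methyl]-5,8-dimethyl-3a,4,5,6,9,9b-hexahydronaphtho[2,1-b]furan-2(1H)-one (C1 epimers) | CN(C)CC1C(=O)O[C@@H]2C[C@@H](C)C3=C(CC(C)=CC3)[C@@H]12
F6 | step 9 | ring-fusion 5a,9a-epoxide of 15 (epoxide expected anti to the C5 methyl; ring-fusion configuration immaterial) | C=C1C(=O)O[C@@H]2C[C@@H](C)C34OC3(CC(C)=CC4)[C@@H]12
F7 | step 9 | ring-fusion 5a,9a-trans-diol from F6 (ring-fusion configuration immaterial) | C=C1C(=O)O[C@@H]2C[C@@H](C)C3(O)CC=C(C)CC3(O)[C@@H]12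
F8 | step 11 | tert-butyl 3-hydroxy-2-methylidenebutanoate (racemic) | CC(O)C(=C)C(=O)OC(C)(C)C
F9 | step 11 | tert-butyl 3-(acetyloxy)-2-methylidenebutanoate (racemic) | CC(OC(C)=O)C(=C)C(=O)OC(C)(C)C
F10 | step 11 | tert-butyl (2E)-2-[(acetyloxy)methyl]but-2-enoate | C/C=C(\COC(C)=O)C(=O)OC(C)(C)C
F11 | step 11 | (2E)-2-[(acetyloxy)methyl]but-2-enoic acid | C/C=C(\COC(C)=O)C(O)=O
F12 | step 11 | (2E)-2-[(acetyloxy)methyl]but-2-enoic 2,4,6-trichlorobenzoic anhydride | C/C=C(\COC(C)=O)C(=O)OC(=O)c1c(Cl)cc(Cl)cc1Cl
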